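The numbers in the tables were generated by integration from invented constants; scatter was added.

If oak and alder were to be judged before anyone ran them, I had dawn and noon to go on, and I built the flask up one step at a time.

the same everywhere: starting material 0.10 M; gas phase 3.4 mM (held)
- dawn: protic impurity 0.025 M; run made earlier
- noon: protic impurity 0.041 M; run made earlier
- oak: protic impurity 0.0260 M; time 25 h
- alder: protic impurity 0.0200 M; time 25 h

| run | time / h | starting material / % | over-reacted product / % | target / % |
|---|---|---|---|---|
| dawn | 1.33 | 74.8 | 0.8 | 1.3 |
| dawn | 4.00 | 47.2 | 0.2 | 6.4 |
| dawn | 8.00 | 28.9 | 0.1 | 10.1 |
| dawn | 10.0 | 21.3 | 0.4 | 12.1 |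
| dawn | 15.0 | 14.4 | 2.7 | 15.0 |
| dawn | 20.0 | 9.1 | 6.3 | 15.7 |
| dawn | 25.0 | 6.6 | 8.0 | 16.5 |
| noon | 1.33 | 74.9 | 0 | 0.6 |
| noon | 4.00 | 44.7 | 0 | 6.7 |
| noon | 8.00 | 29.2 | 1.3 | 12.5 |
| noon | 10.0 | 22.9 | 1.4 | 12.0 |
| noon | 15.0 | 15.4 | 4.8 | 16.1 |
| noon | 20.0 | 8.6 | 6.5 | 14.6 |
| noon | 25.0 | 4.9 | 7.1 | 15.1 |

(each reading ± 1 percentage point)

* which of these there is most of at the end, counted by the starting material in it, oak (target / starting material / over-reacted product)
* which of these there is most of at the end, counted by the starting material in it, alder (target / starting material / over-reacted product)
* final amount of the leader among these, as a percentage of the starting material charged, in oak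
* final amount of the leader among these, as a percentage of the starting material charged, in alder

- a species is counted by the starting material in it: one self-condensation product counts as two
- at the start none of the gas is dissolved
- the numbers in the tables scatter with a standard deviation of 1 percentage point
- candidate steps: dissolved gas + target -> over-reacted product; starting material + dissolved gas -> target; gas phase <-> dissolved gas; 2 starting material -> self-condensation product; dissolved gas -> decomposed reagent; starting material + protic impurity -> quenched substrate

With the main step by itself, starting material + dissolved gas → target, each point of starting material lost reappears as target. But by 25.0 h dawn had lost 93.4% of its charge and held 16.5% of target. Adding the second gas step, from target to over-reacted product, brought in 8.0% more, so dawn's sum was 24.5% and noon's 22.2%. I called the mean of these sums the gas-route fraction, the part of the charge that has passed the gas step by that time: 23.4%.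

The gas these sums used, one per target and two per over-reacted product, averaged 30.9% of the charge, about ten times the 3.40% that a saturated liquid holds. So gas kept flowing in, and I treated the dissolved gas as steady (a quasi-steady state), its intake matching its use. On that reckoning, with the intake and the split between target and over-reacted product held the same, the gas-route fraction runs inversely with the charge.

The rest of dawn's loss, 69 percentage points, I gave to self-condensation product, which takes no gas but competes for the starting material. Last came the protic impurity: noon carried 0.410 of the charge against dawn's 0.250, yet the sums differed by 2.3 points, with each reading scattering by 1 point. Oak lay between these two runs, and alder lay below dawn by a third of that step. So I kept the means for both flasks: over-reacted product at 7.55%, starting material at 5.75%, and target at 15.8%, more than either of the others.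

The forecast named target at 15.7% for oak and target at 15.8% for alder: “Target leads in both, and the two values should be essentially the same.”

Oak gave target at 15.3%, and alder gave target at 15.5%.

    dissolved gas + target → over-reacted product (k = 14.0 L mol⁻¹ h⁻¹)
    starting material + dissolved gas → target (k = 24.0 L mol⁻¹ h⁻¹)
    gas phase ⇌ dissolved gas, rate k3*(csat - [dissolved gas]) (kL = 0.890 h⁻¹)
    2 starting material → self-condensation product (k = 1.10 L mol⁻¹ h⁻¹)
    dissolved gas → decomposed reagent (k = 0.0200 h⁻¹)
    starting material + protic impurity → quenched substrate (k = 0.390 L mol⁻¹ h⁻¹)

Oak's gas-route fraction came to 23.5% and alder's to 23.8%, beside my 23.4%. A neighbouring flask was like alder but charged with 0.17 M of starting material. Spreading the same gas intake over that larger charge gave me 13.7%. The flask held 15.7% of its charge in the two gas products, and target was 10.5%.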